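Count ligand exposure, not hours.

in all of them: starting complex 0.10 M; capture agent 0.0100 M; time 10 h

|  | incoming ligand |
|---|---|
| delta | 0.240 M |
| eta | 0.590 M |
| zeta | 0.0950 M |

    complex with one exchanged + capture agent → trapped intermediate (k1 = 1.1 M⁻¹ h⁻¹)
    starting complex + incoming ligand → leaving ligand + complex with one exchanged (k2 = 1.2 M⁻¹ h⁻¹)
    complex with two exchanged + incoming ligand → leaving ligand + complex with three exchanged (k3 = 0.18 M⁻¹ h⁻¹)
    complex with one exchanged + incoming ligand → leaving ligand + complex with two exchanged (k4 = 0.70 M⁻¹ h⁻¹)
    complex with three exchanged + incoming ligand → leaving ligand + complex with four exchanged (k5 = 1.5 M⁻¹ h⁻¹)

* which of these there is most of at the end, counted by the starting complex in it, delta (complex with one exchanged / complex with two exchanged / complex with four exchanged / starting complex / complex with three exchanged)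
* which of these there is most of at the end, counted by the starting complex in it, eta (complex with one exchanged / complex with two exchanged / complex with four exchanged / starting complex / complex with three exchanged)
* which of these there is most of at the end, counted by the starting complex in it, zeta (complex with one exchanged / complex with two exchanged / complex with four exchanged / starting complex / complex with three exchanged)
* how much there is at the end of the one of these that leads, in percent of the starting complex charged: delta
* how much there is at the end of the one of these that leads, in percent of the starting complex charged: eta
* how much there is at the end of the one of these that leads, in percent of the starting complex charged: zeta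

Start with delta and treat the ligand as steady (pseudo-first-order). Let e be the rate constant of the first exchange times the mean free incoming ligand times the time, so the fraction of starting complex remaining is exp(−e). At the charged ligand, e is 2.88, leaving 5.61% of the starting complex and 31.3% as complex with one exchanged. But that ligand does not stay: with the remainder counted as complex with two exchanged, each complex has taken 1.58 ligands out of 2.40 charged.

Put the mean of the charged and remaining ligand back, and e falls to 1.93. Go round again and it rises to 2.11. The rounds swing, so take their midpoint, 2.02: this is the ligand exposure of delta. It gives 13.2% starting complex, 42.0% complex with one exchanged, and 44.8% further on.

Doubt the capture agent next. In delta, at its charged amount, it takes complex with one exchanged at 0.0110 h⁻¹, slower than the 0.118 h⁻¹ of the ligand at its reckoned mean, so it trims that complex without opening a main route. Complex with two exchanged must still give up a share of the 44.8%, so leave delta's leader open between the two.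

Zeta runs the same way: 1.14, then 0.604, then 0.821. The midpoint 0.713 leaves 49.0% starting complex ahead of 40.7% complex with one exchanged.

In eta, spending 2 ligands per complex gives an exposure of 5.88. The objection here is the drain from complex with two exchanged, which runs at 0.150 of the first exchange's pace after a mean birth at exposure 2.71. That keeps about 57.6% as complex with two exchanged.

The forecast names complex with one exchanged at 40.5% for delta, complex with two exchanged at 56.5% for eta, and starting complex at 50% for zeta, and it reckons by ligand exposure too, because that “makes the consecutive exchange steps linear”. It names a leader for delta where this reckoning left it open.

The flasks give complex with one exchanged at 41.1% for delta, complex with two exchanged at 56.6% for eta, and starting complex at 49.7% for zeta.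

Delta's starting complex of 15.1% reads as an exposure of 1.89, less than the reckoned 2.02. Now take a neighbour of delta charged with 0.41 M of incoming ligand. Its rounds give 4.92, 3.80 and 3.87. The midpoint 3.84 predicts 2.15% starting complex and 20.4% complex with one exchanged. That flask holds 3.24% and 23.3%, and the lead has passed to complex with two exchanged at 54.8%.

The constants used here were set for the occasion; the flask was simulated.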